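The target is cut at its ester C–O bond into veratroyl chloride and an all-cis oxolane diol, itself the reduction product of a β-hydroxy ester. The three contiguous stereocentres of the oxolane ring (O1, C2 aryl, C3, C4 hydroxyl, C5) are set in a single ketoreductase reduction of a racemic 2-aryl-4-oxooxolane-3-carboxylate. The step exploits the C4 ketone beside the C3 ester: C3–H is enolisable, and the C3 enolate can reversibly expel ring oxygen O1 from benzylic C2, so all stereoisomers of the precursor interconvert and drain through the one the enzyme accepts. The precursor arises in one step from a cinnamate and methyl glycolate.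

Key step: step 2

Assumption: the all-cis (2S,3R,4S) configuration is read from the target SMILES, and a ketoreductase of the required sense is taken to be found by screening a commercial enzyme panel.

Step 1
Reactants: 1 methyl 3,4-dimethoxycinnamate; 2 methyl glycolate
Product: 4 racemic methyl 2-(3,4-dimethoxyphenyl)-4-oxooxolane-3-carboxylate, via oxa-Michael diester 3 (not isolated)
Conditions: NaH, THF, 0 °C (until H2 evolution stops); then 1 in DMSO, 0 °C to rt; aq HCl to pH 4
Reagents that add atoms: none
Why: Tandem oxa-Michael addition/Dieckmann condensation: the sodium alkoxide of 2 adds to the β-carbon of 1, the ester enolate of 3 closes onto the glycolate ester (5-exo-trig Claisen acylation), and deprotonation of the β-keto ester by the released methoxide pulls the reversible addition forward, while C2 and C3 form without control, which is harmless because step 2 equilibrates both.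

Step 2
Reactants: 4 racemic methyl 2-(3,4-dimethoxyphenyl)-4-oxooxolane-3-carboxylate
Product: 7 methyl (2S,3R,4S)-2-(3,4-dimethoxyphenyl)-4-hydroxyoxolane-3-carboxylate, via ring-opened benzylidene keto ester 5 (not isolated), via (2S,3S)-cis keto ester 6 (not isolated)
Conditions: engineered NADPH-dependent ketoreductase (anti-Prelog sense, chosen by panel screening), NADP+ (cat.), i-PrOH (10% v/v), triethanolamine·HCl buffer pH 8.5, MgSO4 (cat.), DMSO co-solvent, 35 °C
Reagents that add atoms: none
Why: Proposed new method: in the pH 8.5 buffer 4 should epimerise at C3 through its enol(ate), and the same enolate should expel O1 from benzylic C2 (E1cB retro-oxa-Michael) to give the aryl-conjugated enone 5, whose hydroxyl adds back to either face of C2, so that all four stereoisomers of 4 stay in equilibrium while the ketoreductase, recycled by isopropanol, reduces only 6. The closest known reaction type is the ketoreductase or yeast dynamic kinetic resolution of cyclic α-substituted β-keto esters to cis β-hydroxy esters, in which only the α-centre is labile; lability of the β-centre by reversible ring opening is the untested extension. No ring is closed in the net change, and the transient reclosure of 5 is a 5-endo-trig oxa-Michael addition, the microscopic reverse of the ring opening, helped by the doubly activated acceptor. C2 and C3 are set by the active site, which should bind only the (2S,3S)-cis isomer, and C4 is set by hydride delivery from NADPH to the carbonyl face opposite the ester and aryl groups, which leaves the hydroxyl cis to both. The step needs substrate-isomer and carbonyl-face selectivity under Curtin–Hammett conditions, that is equilibration at C2 and C3 faster than reduction of any other isomer, and the substrate secures this by the acidic C3–H between ketone and ester and by the electron-rich aryl group that stabilises 5. The product 7 has no β-keto ester left, can neither enolise nor ring-open under these conditions, and so should collect as one stereoisomer.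

Step 3
Reactants: 7 methyl (2S,3R,4S)-2-(3,4-dimethoxyphenyl)-4-hydroxyoxolane-3-carboxylate
Product: 8 (3S,4R,5S)-5-(3,4-dimethoxyphenyl)-4-(hydroxymethyl)oxolan-3-ol
Conditions: LiBH4, THF, 0 °C to rt; then MeOH, H2O
Reagents that add atoms: none
Why: Chemoselective hydride reduction of an ester with LiBH4, accelerated by the neighbouring hydroxyl, should give the primary alcohol without touching C2, C3 or C4, since the conditions are too weakly basic for C3 enolisation or retro-aldol opening.

Step 4
Reactants: 8 (3S,4R,5S)-5-(3,4-dimethoxyphenyl)-4-(hydroxymethyl)oxolan-3-ol; 9 veratroyl chloride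
Product: 10 [(2S,3R,4S)-2-(3,4-dimethoxyphenyl)-4-hydroxyoxolan-3-yl]methyl 3,4-dimethoxybenzoate
Conditions: 9 (1.05 equiv), 2,4,6-collidine, CH2Cl2, −40 to 0 °C
Reagents that add atoms: none
Why: Kinetically selective O-acylation with an acid chloride (nucleophilic acyl substitution, Schotten–Baumann-type esterification in an organic medium): the primary hydroxyl should react far faster than the secondary C4 hydroxyl, which is crowded by the cis C3 substituent, and the hindered weak base at low temperature should prevent diacylation and acyl migration, so no stereocentre is affected.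

Compound list
1 | methyl (E)-3-(3,4-dimethoxyphenyl)prop-2-enoate (methyl 3,4-dimethoxycinnamate) | COC(=O)/C=C/c1ccc(OC)c(OC)c1 | starting material
2 | methyl glycolate (methyl 2-hydroxyacetate) | COC(=O)CO | starting material
3 | methyl 3-(3,4-dimethoxyphenyl)-3-(2-methoxy-2-oxoethoxy)propanoate, racemic | COC(=O)COC(CC(=O)OC)c1ccc(OC)c(OC)c1 | intermediate (not isolated)
4 | methyl 2-(3,4-dimethoxyphenyl)-4-oxooxolane-3-carboxylate, racemic and labile at C2 and C3 (2,3-trans and 2,3-cis keto forms plus enol) | COC(=O)C1C(=O)COC1c1ccc(OC)c(OC)c1 | intermediate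
5 | methyl 2-[(3,4-dimethoxyphenyl)methylidene]-4-hydroxy-3-oxobutanoate (either alkene geometry) | COC(=O)C(=Cc1ccc(OC)c(OC)c1)C(=O)CO | intermediate (not isolated)
6 | methyl (2S,3S)-2-(3,4-dimethoxyphenyl)-4-oxooxolane-3-carboxylate (aryl and ester cis) | COC(=O)[C@@H]1C(=O)CO[C@@H]1c1ccc(OC)c(OC)c1 | intermediate (not isolated)
7 | methyl (2S,3R,4S)-2-(3,4-dimethoxyphenyl)-4-hydroxyoxolane-3-carboxylate (aryl, ester and hydroxyl all cis) | COC(=O)[C@@H]1[C@H](O)CO[C@@H]1c1ccc(OC)c(OC)c1 | intermediate
8 | (3S,4R,5S)-5-(3,4-dimethoxyphenyl)-4-(hydroxymethyl)oxolan-3-ol (all cis) | OC[C@@H]1[C@H](O)CO[C@@H]1c1ccc(OC)c(OC)c1 | intermediate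
9 | 3,4-dimethoxybenzoyl chloride (veratroyl chloride) | COc1ccc(C(=O)Cl)cc1OC | starting material
10 | [(2S,3R,4S)-2-(3,4-dimethoxyphenyl)-4-hydroxyoxolan-3-yl]methyl 3,4-dimethoxybenzoate (all cis) | COc1ccc(C(=O)OC[C@@H]2[C@H](O)CO[C@@H]2c2ccc(OC)c(OC)c2)cc1OC | target

Total step count: 4
Longest linear sequence: 4 steps (1 and 2 to 4, then 7, 8 and 10)

Steps most likely to fail

Step 2 (bears the label "Proposed new method:").
- What may go wrong: ring opening and reclosure at C2 may run slower than the reduction, so that the pool is only resolved and half the material stays behind. No panel enzyme may accept the 2,3-cis isomer. The keto ester may hydrolyse and decarboxylate in the basic buffer.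
- Fallback, known chemistry only, setting out from 4 and coming back at 7: O-acetylation of the enol (Ac2O, Et3N, DMAP cat., CH2Cl2, 0 °C) should give racemic methyl 4-acetoxy-2-(3,4-dimethoxyphenyl)-2,5-dihydrofuran-3-carboxylate F1. Heterogeneous hydrogenation (H2, Rh/Al2O3, EtOAc, rt) should add both hydrogens to the C3=C4 bond from the face opposite the C2 aryl group and so give racemic all-cis methyl 4-acetoxy-2-(3,4-dimethoxyphenyl)oxolane-3-carboxylate F2, with relative configuration by substrate control. A lipase (Candida antarctica lipase B, K2HPO4/KH2PO4 buffer pH 7, MTBE, 30 °C) should then hydrolyse the acetate of the (4S) enantiomer to 7, as the Kazlauskas rule predicts with the C3 side as the large and C5 as the medium substituent. The (2R,3R,4R)-acetate F3 stays behind and is separated. At most half of the material is used, but every operation is of a known type.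

Step 1.
- What may go wrong: conjugate addition of the glycolate alkoxide to the electron-rich cinnamate may be slow, so that self-condensation of the glycolate or ring closure in the other Dieckmann direction takes over.
- Fallback, setting out from 1 and coming back at 4 by way of 3, which is isolated this time: conjugate borylation of 1 (B2pin2, CuCl, NaOtBu, Xantphos, MeOH, THF, rt) should give racemic methyl 3-(3,4-dimethoxyphenyl)-3-(4,4,5,5-tetramethyl-1,3,2-dioxaborolan-2-yl)propanoate F4. Oxidation (NaBO3·4H2O, THF/H2O, rt) should give racemic methyl 3-(3,4-dimethoxyphenyl)-3-hydroxypropanoate F5. Rh2(OAc)4-catalysed O–H insertion of methyl diazoacetate (CH2Cl2, rt) should form the ether bond of 3 without any conjugate addition. Dieckmann closure under kinetic control (KOtBu, THF, 0 °C, acidic quench) should then give 4.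

Step 4.
- What may go wrong: discrimination between the primary and the secondary hydroxyl may be too low (diacylation), or the acyl group may migrate across the cis-1,3-diol during reaction or work-up.
- Fallback, setting out from 7 and coming back at 10: silylation of the C4 hydroxyl (TBSOTf, 2,6-lutidine, CH2Cl2, −78 to 0 °C) should give the all-cis silyl ether methyl (2S,3S,4S)-4-[tert-butyl(dimethyl)silyl]oxy-2-(3,4-dimethoxyphenyl)oxolane-3-carboxylate F6. Reduction (LiBH4, THF, 0 °C to rt) should give the primary alcohol [(2S,3S,4S)-4-[tert-butyl(dimethyl)silyl]oxy-2-(3,4-dimethoxyphenyl)oxolan-3-yl]methanol F7. Acylation with 9 (Et3N, DMAP cat., CH2Cl2, 0 °C to rt) should give the protected ester [(2S,3S,4S)-4-[tert-butyl(dimethyl)silyl]oxy-2-(3,4-dimethoxyphenyl)oxolan-3-yl]methyl 3,4-dimethoxybenzoate F8. Desilylation under acidic conditions that do not promote acyl migration (HF·pyridine, THF, 0 °C to rt) should give 10.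

Further compounds
F1 | step 2 | methyl 4-acetoxy-2-(3,4-dimethoxyphenyl)-2,5-dihydrofuran-3-carboxylate, racemic | COC(=O)C1=C(OC(C)=O)COC1c1ccc(OC)c(OC)c1
F2 | step 2 | methyl (2S,3S,4S)-4-acetoxy-2-(3,4-dimethoxyphenyl)oxolane-3-carboxylate as the racemate (all cis; one enantiomer drawn) | COC(=O)[C@@H]1[C@H](OC(C)=O)CO[C@@H]1c1ccc(OC)c(OC)c1
F3 | step 2 | methyl (2R,3R,4R)-4-acetoxy-2-(3,4-dimethoxyphenyl)oxolane-3-carboxylate (all cis, unreacted enantiomer) | COC(=O)[C@H]1[C@@H](OC(C)=O)CO[C@H]1c1ccc(OC)c(OC)c1
F4 | step 1 | methyl 3-(3,4-dimethoxyphenyl)-3-(4,4,5,5-tetramethyl-1,3,2-dioxaborolan-2-yl)propanoate, racemic | COC(=O)CC(B1OC(C)(C)C(C)(C)O1)c1ccc(OC)c(OC)c1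
F5 | step 1 | methyl 3-(3,4-dimethoxyphenyl)-3-hydroxypropanoate, racemic | COC(=O)CC(O)c1ccc(OC)c(OC)c1
F6 | step 4 | methyl (2S,3S,4S)-4-[tert-butyl(dimethyl)silyl]oxy-2-(3,4-dimethoxyphenyl)oxolane-3-carboxylate (all cis) | COC(=O)[C@@H]1[C@H](O[Si](C)(C)C(C)(C)C)CO[C@@H]1c1ccc(OC)c(OC)c1
F7 | step 4 | [(2S,3S,4S)-4-[tert-butyl(dimethyl)silyl]oxy-2-(3,4-dimethoxyphenyl)oxolan-3-yl]methanol (all cis) | OC[C@@H]1[C@H](O[Si](C)(C)C(C)(C)C)CO[C@@H]1c1ccc(OC)c(OC)c1
F8 | step 4 | [(2S,3S,4S)-4-[tert-butyl(dimethyl)silyl]oxy-2-(3,4-dimethoxyphenyl)oxolan-3-yl]methyl 3,4-dimethoxybenzoate (all cis) | COc1ccc(C(=O)OC[C@@H]2[C@H](O[Si](C)(C)C(C)(C)C)CO[C@@H]2c2ccc(OC)c(OC)c2)cc1OC
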